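Start from a ratio: in Monday's and Friday's runs, which fed the same reagent to the same racemate, divide the left-handed substrate lost by the stall by the catalyst charged.

| flask | left-handed substrate | right-handed substrate | reagent | free catalyst | remark | time |
|---|---|---|---|---|---|---|
| Monday's | 0.10 M | 0.10 M | 0.060 M (fed, over 50 h) | 8.7 mM | run made earlier; the fed solution adds 0.10 times the starting volume |  |
| Friday's | 0.10 M | 0.10 M | 0.060 M (fed, over 50 h) | 20 mM | run made earlier; the fed solution adds 0.10 times the starting volume |  |
| flask | 0.10 M | 0.10 M | 0.0600 M (fed, over 50 h) | 13 mM | the fed solution adds 0.10 times the starting volume | 8.0 d |

- Monday's (time / d: left-handed substrate / %, right-handed substrate / %): 0.833: 48.4, 49.8; 2.50: 45.4, 50.3; 4.00: 45.4, 49.9; 6.00: 44.8, 49.9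
- Friday's (time / d: left-handed substrate / %, right-handed substrate / %): 1.67: 42.5, 50.1; 3.00: 41.0, 49.7; 5.00: 40.2, 50.5; 6.00: 40.1, 50.3

(standard deviation of a reading: 0.5 percentage points)

* part of the left-handed substrate and right-handed substrate charged together that has reacted at 8.0 d
* excess of left-handed product over right-handed product in the product at 8.0 d
* excess of right-handed substrate over left-handed substrate among what is left of the two at 8.0 d

- free catalyst is single-handed; left-handed substrate and right-handed substrate are mirror images of each other, charged as a racemate, each of them at the stated concentration
- charges are per starting volume, the dose included; the dosed solution carries all of it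
- what was read earlier has a scatter of 0.5 percentage points, one standard deviation
- an excess is below zero if the other one leads

Averaging the last two readings of each run, you find that Monday's run lost 9.80 mM and Friday's run 19.7 mM. Friday's loss is thus 2.01 times Monday's for 2.30 times the catalyst, so I read the stall as following the [free catalyst] charged, and the mean ratio gives 1.06 mol of left-handed product per mol of catalyst charged, the turnover number.

Now take two extremes of the flask. If its catalyst lasted, reagent would be the limiting reagent, and at one reagent per product 0.0600 M would convert 30.0% of the charge. If its catalyst stops at the turnover number, you get 13.7 mM of product, or 6.86% of the charge. I place the flask near the second extreme: Friday's run stalled below its reagent charge, and the flask holds more catalyst than Monday's run but less than Friday's. With right-handed substrate level near half the charge, my reckoning puts the excess of right-handed substrate over left-handed substrate near 7.37%.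

The forecast, holding that “Product therefore stops at about one equivalent of catalyst”, gave 6.7% of the charge reacted, an excess of left-handed product of 97% and an excess of right-handed substrate of 7%.

The flask gives 6.90% of the charge reacted, an excess of left-handed product of 96.9% and an excess of right-handed substrate of 7.18%, and the part reacted comes to 1.06 mol of product per mol of catalyst charged.

    reagent ⇌ dormant form (K = 4.80, k = 4.10 × 10⁻⁶ s⁻¹)
    reagent + free catalyst + left-handed substrate → free catalyst + left-handed product (k = 0.0110 M⁻² s⁻¹)
    reagent + free catalyst + right-handed substrate → free catalyst + right-handed product (k = 1.60 × 10⁻⁴ M⁻² s⁻¹)
    free catalyst → spent catalyst (k = 1.10 × 10⁻⁵ s⁻¹)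
    2 reagent → self-condensation product (k = 1.10 × 10⁻⁴ M⁻¹ s⁻¹)

In the flask at 1.98 d, left-handed substrate has a half-life of 18 d by its step to product, whereas free catalyst halves by its own loss in 0.729 d, far faster. By 4.00 d the flask's free catalyst stands at 2.23% of its charge. The step to product is first order in [reagent], so if the turnover number went with the reagent charge, a neighbour flask with 0.15 M of reagent, like this flask in its other charges, would have 2.65, giving 17.2% of the charge reacted. The computed neighbour flask reaches less, 13.8% reacted, which is 2.12 mol of product per mol of catalyst charged.

(The numbers in the tables are simulated with constants of no real substance, noise included.)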